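All runs were computed with constants of no real substance; noise was put on by code.

Commit to one number, the leak, and skip any further run for this question. You asked for a quick figure on how much of the product stays target in red, grey and green.

in all of them: electrophile 41 mM; protonated nucleophile 123 mM

|  | free base | remark | time |
|---|---|---|---|
| gamma | 8.4 mM | run made earlier |  |
| beta | 54 mM | run made earlier |  |
| red | 15.0 mM |  | 8.0 h |
| grey | 30.0 mM |  | 8.0 h |
| green | 60.0 mM |  | 8.0 h |

- gamma (time / h: target / %, isomer of the product / %): 0.333: 0, 1; 0.500: 5, 1; 0.833: 5, 0; 1.33: 7, 0; 2.50: 8, 1; 4.00: 14, 1
- beta (time / h: target / %, isomer of the product / %): 0.333: 12, 0; 0.500: 16, 0; 0.833: 25, 1; 1.33: 30, 0; 2.50: 42, 0; 4.00: 48, 1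

(readings scatter by 1.5 percentage points)

- what was read earlier has a scatter of 1.5 percentage points, one standard deviation
- steps under discussion: target <-> isomer of the product; electrophile + nucleophile -> acid set free + target; nucleophile + acid set free <-> protonated nucleophile; acid set free + free base <-> salt of the base
- "hardly changes" means that all values lie within two and a half points (for a concentration: within two and a half percent of the largest)

* share of target in all that became target or isomer of the product for red, grey, green, in this order
* the course of these numbers from the first flask to the last (hardly changes / rises, then falls / falls all the way / falls, then rises / rises all the way)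

Start from the step target <-> isomer of the product, which has no [free base] in it. Write isomer over target as leak times mean age, ignoring the way back. Then add up beta's target curve by trapezoids to 4.00 h, which gives 1.34 h in units of the whole charge.

For the first round, pretend target appeared evenly, so its mean age is 2.00 h, half of the time, and the leak comes to 0.0104 /h. Now put the curve back in. Beta's target rose early, so dividing the area by the final target gives a mean age of 2.80 h, older than the first guess. The isomer reading of 1 % over that area gives 0.00744 /h: this is the leak, the first-order rate constant of target turning into isomer. Treat it as a reading, since the scatter of 1.5 percentage points is larger than the isomer read.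

Scale beta's age to 8.0 h for all three flasks, an assumption of mine, which gives 5.60 h. My share is then 96.0 % in each flask, with no course across them.

Your forecast reads 99.3 %, 99 %, 98.8 %, hardly changes, on the grounds “So isomerisation is very slow, with k at most about 0.005 per hour.” We part on the level of the share and agree on its course.

The flasks give 94.9 %, 94.7 % and 94.7 % for red, grey and green, so the course hardly changes, on this scheme:

    target ⇌ isomer of the product (K = 0.610, k = 1.58 × 10⁻⁴ /min)
    electrophile + nucleophile → acid set free + target (k = 0.174 /M/min)
    nucleophile + acid set free ⇌ protonated nucleophile, settled at all times (K = 20000 /M)
    acid set free + free base ⇌ salt of the base, settled at all times (K = 21000 /M)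

Target's forward half-life in red is 73 h, longer than the 8.0 h of the run. Put the leak on green: its 62.5 % of target at 8.00 h, times leak and age, gives 2.60 % of isomer, and green holds 3.46 %.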